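The data come from a simulation with made-up constants; the scatter is artificial.

The number to hold is 0.679: read from the grey run at 8.00 h, this is the free share f, the part of the electrophile not yet made into target that still stands as electrophile and not as dormant form.

| flask | electrophile | free base | gas | remark | time |
|---|---|---|---|---|---|
| grey | 26 mM | 25.5 mM | 2 mM (held) | run made earlier |  |
| Wednesday's | 17 mM | 26.0 mM | 2.0 mM (held) |  | 40 h |
| Friday's | 17 mM | 38.0 mM | 2.0 mM (held) |  | 40 h |

- grey (time / h: electrophile / %, target / %): 0.667: 94.4, 0; 1.00: 93.5, 1.5; 1.33: 88.6, 0; 2.50: 81.7, 1.4; 3.00: 80.2, 2.4; 5.00: 70.6, 3.7; 8.00: 63.4, 6.6

(readings scatter by 1 percentage point)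

- part of the electrophile that has reacted at the end, Wednesday's
- part of the electrophile that has reacted at the end, Friday's
- what raising the concentration of free base from its lowest to its highest value here does to the part of the electrophile that has reacted (changes below 5 percentage points count as none) (no change / it rises / it falls)

- at the start none of nucleophile is dissolved
- the numbers in the tables scatter with a standard deviation of 1 percentage point
- on the list of suspects stand: electrophile <-> dormant form; acid set free + free base <-> salt of the base; nucleophile + acid set free <-> protonated nucleophile; electrophile + nucleophile -> acid set free + target; gas <-> nucleophile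
- what has gone from electrophile into another species counts as reacted, even if it can come back
- no earlier run changes the charge of free base; that part of a forecast is a guess

Follow one molecule of electrophile. It has either become target, with chance P, or it sits in the pool of electrophile plus dormant form, where it is free with chance f. So the part reacted is 1 − f(1 − P).

Now read the grey table down its last rows. At 3.00 h, f is 0.822, at 5.00 h it is 0.733, and at 8.00 h it is 0.679. The fall per hour gets slower, but f is still moving, so I treat 0.679 as a high value.

The target column shows the pool draining. Target at 6.6% by 8.00 h means a decay exp(−λt) with λ = 0.00853 /h, a pseudo-first-order rate if nucleophile holds steady. Its time constant of 117 h is longer than the 40 h run.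

My reckoning carries both values over to the new charge. By this estimate target comes to 28.9%, and the part reacted to 51.8%, which I hold as a low figure for Wednesday's. Free base stands on neither branch of this fork, so I give Friday's the same, as a guess.

The forecast is higher than mine: 60% (52% to 70%) for Wednesday's, 61% (52% to 73%) for Friday's, and no change. It reads the early loss as “reversible parking in the dormant form”.

Wednesday's flask gives 57.5% and Friday's 57.6%, a change of 0.067 percentage points, so no change.

    electrophile ⇌ dormant form (K = 0.570, k = 0.0870 /h)
    acid set free + free base ⇌ salt of the base, settled at all times (K = 49.0 /M)
    nucleophile + acid set free ⇌ protonated nucleophile, settled at all times (K = 29000 /M)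
    electrophile + nucleophile → acid set free + target (k = 15.0 /M/h)
    gas ⇌ nucleophile, rate k5*(csat - [nucleophile]) (kL = 0.280 /h)

At 40.0 h, Wednesday's holds target 31.5%, and with that target the reading f gives 53.5% reacted. A neighbour of Wednesday's, charged with 4.2 mM of electrophile, holds target 44.2% at 40.0 h; there f gives 62.1%, and the part of the electrophile reacted in that flask is 65.9%.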